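## The problem

The target is a labdane with a cis-fused decalin. In labdane numbering (ring A is C1–C5 and C10, ring B is C5–C10), H5, the C20 methyl on C10, the C19 methyl ester on C4 and the C9 side chain all lie on one face, and C8 carries an exocyclic methylene. Four stereocentres sit on the bicycle (C4, C5, C9, C10), two of them quaternary and three contiguous; two more (C13, C14) form a trisubstituted epoxy alcohol at the end of the side chain. C10 has no hydrogen and no neighbouring group through which it could be corrected, so it must be set absolutely and early. Once it is in place, the tether geometry can dictate C5 and the folded cis-decalin can dictate C9, whereas C13 and C14 are too remote for substrate control and need a reagent. C4 is the delicate centre: it is quaternary and its two exocyclic groups differ only as methyl and ester, so it has to be fixed in the bond-forming event that creates it. The 2,3-epoxy alcohol does not survive acid, Lewis acids, strong nucleophiles or base-induced Payne migration, and the 8(17)-alkene moves into the ring under acid or metal hydride catalysis, so both belong at the end of the route. The enabling feature is C10 itself: it bears a methyl and three carbon arms, two of which (C5, C9) lie in ring B, so ring B at the dienone oxidation level (C7 carbonyl, C5=C6, C8=C9) is a 4-methyl-4-alkylcyclohexa-2,5-dienone with a mirror plane, while the third arm C1–C2–C3–C4 ends in a carbon made acidic by the C19 ester and a C3 ketone and can reach C5 of either enantiotopic enone arm.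

## Retrosynthesis

The two oxirane C–O bonds at C13 and C14 are cut first, leading through allylic alcohol 33 to its silyl ether 32. The epoxide is the most fragile group and its stereocentres are beyond the reach of the ring system, so a Sharpless asymmetric epoxidation as the last step is preferred over carrying an epoxide through organometallic and palladium chemistry. The forward reaction must select the allylic alcohol over the exocyclic methylene (hydroxyl direction does this) and give the (13R,14R) series.

The C7 methylene of 32 is traced to an oxygenated C7: allylic carbonate 31, alcohol 30 and the 7-oxo-8(17)-ene 29. The C7 carbonyl is inherited from the dienone, so instead of transposing it to C8 for a Wittig reaction, C17 is placed on C8 through the C7 enolate and the C7 oxygen is then removed by allylic hydride delivery. The forward palladium-catalysed reduction must put the hydride on the ring terminus C7 of the allyl system and not on C17.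

Enone 29 is cut at C8–C17 and C9–C11, giving silyl enol ether 26 and then enone 16 plus the side-chain bromide 24. The enone left over from the key step offers exactly these two positions, C9 as its electrophilic beta carbon and C8 as its alpha carbon. Bringing the whole chain with its E alkene in one bond formation avoids any olefination on the decalin. The forward conjugate addition must occur at a neopentyl carbon and on the face that carries the C20 methyl, and the enolate regiochemistry must be kept.

Enone 16 is related to diketone 13 by reinstating the C3 oxygen (through thionocarbonate 15 and alcohol 14). This oxygen is what made C4 acidic, and it is removed while the molecule is still small. The forward sequence has to tell the C3 ketone from the C7 enone, which a low-temperature borohydride reduction can do.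

Diketone 13 is cut at C4–C5, opening ring A to the dienone keto ester 12. Other cuts of ring A (C1–C10, C3–C4, C5–C10) would not use the hidden symmetry of ring B, whereas this one turns the problem of the unepimerisable C10 into the choice between two enantiotopic enone arms. Compound 12 is achiral apart from its labile C4 and has one ring, so three stereocentres and ring A are asked of one catalytic step.

Keto ester 12 is cut at C3–C4 (a C-acylation of acid 10), acid 10 comes from ester 9, and dienone 9 from enone 8 by dehydrogenation at C8–C9. Enone 8 is cut at C9–C10 and C5–C6 (Robinson annulation of aldehyde 5 with methyl vinyl ketone 6), and 5 at C1–C10 (enamine Michael addition of propanal 1 to methyl acrylate 2). Each step is a textbook reaction on an achiral or racemic substrate.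

Bromide 24 is traced through alcohol 23 and bis-silyl ether 22 to allylic alcohol 21, which is cut at C13–C16 and C14–C15 to the silyl ether 18 of but-3-yn-1-ol 17. A syn carbometalation of the alkyne sets the E geometry once and for all, which an olefination could not guarantee.

## Roads not taken

Alternative 1: Ring B would be cut at C7–C8 and C9–C10. 2-Methoxy-3-methylphenol A1 would be dearomatised oxidatively to the masked ortho-benzoquinone 6,6-dimethoxy-5-methylcyclohexa-2,4-dienone A2, which would be trapped at once by maleic anhydride A3 in a Diels–Alder reaction to give the endo bicyclo[2.2.2]octenone anhydride A4.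
- Merits: the materials are cheap, the sequence is two operations, regio- and endo-selectivity of such cycloadditions are dependable, and the quaternary C10 and C9 are set together with C11 and C17 already attached as carboxyl carbons.
- Weak points: A4 is racemic because nothing chiral takes part. Its two anhydride carbonyls (future C11 and C17) are nearly equivalent and must be told apart. The C1–C2 bridge must be cleaved between C2 and C7 and both its oxygens removed. The stereocentre made at C8 is destroyed in the target. Ring A, with the quaternary C4 and the cis fusion at C5, is not addressed at all, since C5 is still an alkene carbon.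
- Comparison: as a bond-forming event this cycloaddition is more certain than an organocatalytic Michael addition whose C4 selectivity is unproven. Against that the chosen plan sets catalyst-derived absolute configuration and a key step that solves the harder half of the decalin (C4, C5, C10 and ring A), leaving only C9.

Alternative 2: The cuts are C10–C20 and C9–C11. A methyl cuprate would add to C10 of the ring-fusion enone methyl 1-methyl-6-oxo-1,2,3,4,6,7,8,8a-octahydronaphthalene-1-carboxylate A5, and the C8 enolate would be allylated at C9 to give the cis-fused 9-allyl-8-ketone A6.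
- Merits: the carbonyl ends at C8, so a single Wittig methylenation gives the exocyclic alkene. In this respect the alternative is better than the chosen plan, which needs steps 16 to 19 to turn a C7 carbonyl into the same alkene. The cis fusion follows the usual course of cuprate additions to octalones.
- Weak points: A5 must already contain C4 and C5 in the correct relative and absolute configuration, so the hardest problem is moved, not solved. The addition builds a quaternary C10 next to C5, which itself carries the quaternary C4. The enolate regenerated at a neopentyl position is sluggish toward allylation, and the allyl group must enter cis to the methyl just placed on the adjacent carbon. The allyl group supplies only C11 to C13, so the E trisubstituted alkene, C16 and C14–C15 would have to be built on the decalin in several steps, including an olefination of limited E selectivity and an ester reduction beside the C19 ester.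
- Comparison: against the better handling of C8 the chosen plan sets a catalytic enantioselective origin for C4, C5 and C10 and the delivery of the complete side chain in one bond.

Alternative 3: Both rings would be cut at C3–C4 and C5–C10. The triene A7 (an E 2-methyl enoate C4=C5 joined through C6–C9 to a Z diene C10=C1–C2=C3, with a C8 dioxolane and the finished side chain on C9) would undergo a thermal intramolecular Diels–Alder reaction to the cis-fused octalin A8.
- Merits: this is the most convergent plan. Both rings and C4, C5 and C10 arise in one step, the enoate geometry is transferred stereospecifically into the C4/C5 relationship, the Z diene enforces the cis fusion, and no oxygen has to be removed from C3 or C7. C8 already carries a masked carbonyl for direct methylenation. If the cycloaddition worked, the sequence after it would be shorter than the one after 13.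
- Weak points: the diene terminus C10 is fully substituted and Z, so the reactive s-cis conformer is reached only against allylic strain and a 1,5-hydrogen shift competes on heating. The dienophile is trisubstituted and activated by a single ester, so high temperatures are needed. Facial selectivity rests only on C9, which must be made enantiopure beforehand next to a carbonyl carbon. A7 itself, with its Z trisubstituted diene, is long to assemble.
- Comparison: against its superior convergence the chosen plan sets a key step that runs near ambient temperature, absolute configuration created by a catalyst from an achiral six-step precursor, and reactivity that does not depend on a reluctant diene.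

Key step: step 6

Remarks on the chemistry (assumptions):
- Potassium methyl methylmalonate is taken as a purchased reagent; it is otherwise one half-saponification away from dimethyl methylmalonate.
- The sense of induction of the thiourea catalyst in step 6 cannot be fixed by analogy; of the quinine- and quinidine-derived pseudoenantiomers, the one that furnishes 13 is used.
- Compounds 14, 15, 30 and 31 are carried as epimer mixtures at the carbinol carbon (C3 or C7), which is removed later; their SMILES leave that centre open.
- Labdane-type names below refer to the cis-fused skeleton of the target, with H5, the C20 methyl, the C19 ester and C11 on one face.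

## Route

Step 1
Reactants: 1 propanal; 2 methyl acrylate
Product: 5 methyl 4-methyl-5-oxopentanoate (racemic), via propanal pyrrolidine enamine 3 (not isolated), via adduct enamine 4 (not isolated)
Conditions: pyrrolidine, K2CO3, 0 °C; then 2, MeCN, reflux; then AcOH, H2O, rt
Reagents that add atoms: water, O; pyrrolidine, C1CCNC1 (present only in intermediates 3 and 4)
Why: Stork enamine Michael addition; the enamine of propanal adds once to the acrylate and hydrolysis releases the mono-alkylated aldehyde. The new centre (future C10) is racemic, which is immaterial because it becomes the prochiral carbon of the dienone.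

Step 2
Reactants: 5 methyl 4-methyl-5-oxopentanoate; 6 methyl vinyl ketone
Product: 8 methyl 3-(1-methyl-4-oxocyclohex-2-en-1-yl)propanoate (racemic), via keto aldehyde 7 (not isolated)
Conditions: H2SO4 (cat.), PhMe, 45 °C, then reflux (Dean–Stark)
Reagents that add atoms: none
Why: Acid-catalysed Robinson annulation; the enol of the alpha-branched aldehyde adds to the enone and the 1,5-keto aldehyde closes by aldol condensation to the 4,4-disubstituted cyclohexenone.

Step 3
Reactants: 8 methyl 3-(1-methyl-4-oxocyclohex-2-en-1-yl)propanoate
Product: 9 methyl 3-(1-methyl-4-oxocyclohexa-2,5-dien-1-yl)propanoate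
Conditions: DDQ, 1,4-dioxane, reflux
Reagents that add atoms: none
Why: Quinone dehydrogenation at the alpha-prime/beta-prime position of a cyclohexenone gives the cross-conjugated dienone; the quaternary carbon excludes aromatisation. The product is achiral with two enantiotopic enone arms.

Step 4
Reactants: 9 methyl 3-(1-methyl-4-oxocyclohexa-2,5-dien-1-yl)propanoate
Product: 10 3-(1-methyl-4-oxocyclohexa-2,5-dien-1-yl)propanoic acid
Conditions: LiOH·H2O, THF/H2O, 0 °C to rt; then aq. HCl
Reagents that add atoms: lithium hydroxide, [Li+].[OH-]
Why: Saponification of an unhindered methyl ester; the dienone tolerates cold hydroxide, and the free acid is needed for acyl transfer.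

Step 5
Reactants: 10 3-(1-methyl-4-oxocyclohexa-2,5-dien-1-yl)propanoic acid
Product: 12 methyl 2-methyl-5-(1-methyl-4-oxocyclohexa-2,5-dien-1-yl)-3-oxopentanoate (C2 epimers), via acyl imidazolide 11 (not isolated)
Conditions: 1,1'-carbonyldiimidazole, THF, rt; then potassium methyl methylmalonate, MgCl2, Et3N, MeCN, rt; cold aq. HCl
Reagents that add atoms: potassium methyl methylmalonate, COC(=O)C(C)C(=O)[O-].[K+]; 1,1'-carbonyldiimidazole, O=C(n1ccnc1)n1ccnc1 (its imidazole is present only in intermediate 11)
Why: Masamune–Brooks homologation; the magnesium enolate of the malonate half ester is C-acylated by the imidazolide and loses CO2 on acidic quench, so no strong base meets the dienone. The acidic quench also prevents a premature, racemic cyclisation; the C2 centre (labdane C4) epimerises freely.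

Step 6
Reactants: 12 methyl 2-methyl-5-(1-methyl-4-oxocyclohexa-2,5-dien-1-yl)-3-oxopentanoate
Product: 13 methyl (1R,4aR,8aS)-1,4a-dimethyl-2,7-dioxo-1,2,3,4,4a,7,8,8a-octahydronaphthalene-1-carboxylate
Conditions: 1-[3,5-bis(trifluoromethyl)phenyl]-3-(9-deoxy-9-epi-quinin-9-yl or 9-deoxy-9-epi-quinidin-9-yl)thiourea (10 mol %, using the pseudoenantiomer that gives the (1R,4aR,8aS) diketone), PhMe, 0 °C to rt
Reagents that add atoms: none
Why: The quinuclidine nitrogen deprotonates the keto ester and holds the hydrogen-bonded Z enolate as an ion pair while the thiourea binds the dienone carbonyl, so that C4 adds to C5 of one enone arm in an intramolecular Michael addition and the C6 enolate is protonated by the ammonium ion. The closest known reaction type is the cinchona thiourea- or urea-catalysed desymmetrisation of 4,4-disubstituted cyclohexadienones by tethered stabilised carbon acids, together with thiourea-catalysed additions of 2-substituted 3-keto esters to enones that create quaternary centres. Ring A closes in the 6-exo-trig mode. C10 is fixed by the enantiotopic arm that the catalyst presents to the enolate. C5 follows from C10, because the three-carbon tether reaches C5 only on its own face, which enforces the cis fusion. C4 is fixed by the enolate face: in the chair-like transition state the Z enolate places the C4 methyl pseudo-axial and the ester equatorial, and the chair that turns this methyl away from the C20 methyl avoids a methyl/methyl 1,3-diaxial contact and leaves the ester cis to H5. The step therefore needs arm selectivity, secured by the catalyst, and enolate-face selectivity, secured by the bound Z enolate and this chair preference; the second is the less certain. Because C4 ends quaternary, neither a second addition nor epimerisation can follow.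

Step 7
Reactants: 13 methyl (1R,4aR,8aS)-1,4a-dimethyl-2,7-dioxo-1,2,3,4,4a,7,8,8a-octahydronaphthalene-1-carboxylate
Product: 14 methyl 2-hydroxy-1,4a-dimethyl-7-oxo-1,2,3,4,4a,7,8,8a-octahydronaphthalene-1-carboxylate (ring centres as in 13; labdane C3 carbinol epimers)
Conditions: NaBH4, CH2Cl2/MeOH (1:1), −78 °C
Reagents that add atoms: none
Why: Chemoselective borohydride reduction; at low temperature a saturated ketone, here further activated by the adjacent ester, is reduced ahead of a conjugated enone, as with the saturated carbonyl of Wieland–Miescher-type diketones. The carbinol configuration is irrelevant.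

Step 8
Reactants: 14 methyl 2-hydroxy-1,4a-dimethyl-7-oxo-octahydronaphthalene-1-carboxylate
Product: 15 O-phenyl thionocarbonate of 14 (labdane C3–OC(S)OPh)
Conditions: PhOC(S)Cl, pyridine, DMAP, CH2Cl2, 0 °C to rt
Reagents that add atoms: O-phenyl chlorothionoformate, ClC(=S)Oc1ccccc1
Why: Acylation under neutral, DMAP-catalysed conditions prepares the Barton–McCombie substrate without forming the alkoxide, which could undergo retro-aldol cleavage next to the quaternary ester carbon.

Step 9
Reactants: 15 O-phenyl thionocarbonate of 14
Product: 16 methyl (1S,4aR,8aS)-1,4a-dimethyl-7-oxo-1,2,3,4,4a,7,8,8a-octahydronaphthalene-1-carboxylate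
Conditions: Bu3SnH (excess, concentrated), AIBN (cat.), PhSeSePh (cat.), PhMe, 90 °C
Reagents that add atoms: none
Why: Barton–McCombie deoxygenation; the stannyl radical attacks the thiocarbonyl far faster than the enone. High hydride concentration with catalytic benzeneselenol should let hydrogen transfer outrun 5-exo attack of the C3 radical on the enone carbon C9.

Step 10
Reactants: 17 but-3-yn-1-ol
Product: 18 tert-butyl(but-3-yn-1-yloxy)dimethylsilane
Conditions: TBSCl, imidazole, CH2Cl2, 0 °C to rt
Reagents that add atoms: tert-butyldimethylsilyl chloride, CC(C)(C)[Si](C)(C)Cl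
Why: Standard silylation; the ether tolerates trimethylaluminium and can later be removed beside a TBDPS ether.

Step 11
Reactants: 18 tert-butyl(but-3-yn-1-yloxy)dimethylsilane
Product: 21 (E)-5-(tert-butyldimethylsilyloxy)-3-methylpent-2-en-1-ol, via alkenylalane 19 (not isolated), via lithium alkenylaluminate 20 (not isolated)
Conditions: Me3Al, Cp2ZrCl2 (cat.), CH2Cl2, 0 °C to rt; then n-BuLi, THF/hexane, −78 °C; (CH2O)n, −78 °C to rt; H2O
Reagents that add atoms: trimethylaluminium, C[Al](C)C; formaldehyde (from paraformaldehyde), C=O; n-butyllithium, [Li]CCCC (its atoms are present only in intermediate 20)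
Why: Negishi zirconium-catalysed carboalumination adds methyl and aluminium syn, with methyl on the internal carbon; the aluminate is hydroxymethylated with retention. This fixes the E geometry of the future C13=C14 bond.

Step 12
Reactants: 21 (E)-5-(tert-butyldimethylsilyloxy)-3-methylpent-2-en-1-ol
Product: 22 (E)-1-(tert-butyldiphenylsilyloxy)-5-(tert-butyldimethylsilyloxy)-3-methylpent-2-ene
Conditions: TBDPSCl, imidazole, CH2Cl2, rt
Reagents that add atoms: tert-butyldiphenylsilyl chloride, CC(C)(C)[Si](Cl)(c1ccccc1)c1ccccc1
Why: Silylation of the allylic alcohol with the more acid-stable group, which must last until step 20.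

Step 13
Reactants: 22 (E)-1-(tert-butyldiphenylsilyloxy)-5-(tert-butyldimethylsilyloxy)-3-methylpent-2-ene
Product: 23 (E)-5-(tert-butyldiphenylsilyloxy)-3-methylpent-3-en-1-ol
Conditions: CSA (cat.), MeOH/CH2Cl2, 0 °C
Reagents that add atoms: none
Why: Acid-catalysed methanolysis removes a primary TBS ether much faster than a primary TBDPS ether, which frees only the homoallylic hydroxyl.

Step 14
Reactants: 23 (E)-5-(tert-butyldiphenylsilyloxy)-3-methylpent-3-en-1-ol
Product: 24 (E)-(5-bromo-3-methylpent-2-en-1-yloxy)(tert-butyl)diphenylsilane
Conditions: CBr4, PPh3, CH2Cl2, 0 °C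
Reagents that add atoms: carbon tetrabromide, BrC(Br)(Br)Br
Why: Appel bromination of a primary alcohol under neutral conditions; the allylic silyl ether and the alkene geometry are untouched.

Step 15
Reactants: 24 (E)-(5-bromo-3-methylpent-2-en-1-yloxy)(tert-butyl)diphenylsilane; 16 methyl (1S,4aR,8aS)-1,4a-dimethyl-7-oxo-1,2,3,4,4a,7,8,8a-octahydronaphthalene-1-carboxylate
Product: 26 methyl 15-(tert-butyldiphenylsilyloxy)-7-(trimethylsilyloxy)-17-norlabda-7,13E-dien-19-oate (cis-fused; C11 cis to the C20 methyl), via Grignard reagent 25 (not isolated)
Conditions: Mg, THF, rt; then CuBr·SMe2 (10 mol %), TMSCl, HMPA, 16, THF, −78 to −40 °C; Et3N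
Reagents that add atoms: chlorotrimethylsilane, C[Si](C)(C)Cl; magnesium, [Mg] (present only in intermediate 25)
Why: Copper-catalysed conjugate addition of a Grignard reagent, accelerated by TMSCl/HMPA, a combination that works at the neopentyl beta carbon of 4,4-disubstituted cyclohexenones. Axial attack at C9 should come anti to the axial C10–C1 bond on the convex face carrying H5 and the C20 methyl, since the other face is blocked by C4 in the alternative half-chair; this sets C9. The silyl enol ether keeps the C7–C8 enolate regiochemistry.

Step 16
Reactants: 26 methyl 15-(tert-butyldiphenylsilyloxy)-7-(trimethylsilyloxy)-17-norlabda-7,13E-dien-19-oate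
Product: 29 methyl 15-(tert-butyldiphenylsilyloxy)-7-oxolabda-8(17),13E-dien-19-oate (cis-fused), via Mannich base 27 (not isolated), via ammonium iodide 28 (not isolated)
Conditions: Eschenmoser's salt (CH2=NMe2+ I−), CH2Cl2, rt; MeI, rt; aq. NaHCO3, rt
Reagents that add atoms: dimethylmethylideneammonium iodide, C=[N+](C)C.[I-]; iodomethane, CI (its methyl is present only in intermediate 28)
Why: Mannich reaction of the silyl enol ether at C8, N-methylation and beta-elimination of trimethylamine (Eschenmoser methylenation) give the alpha-methylene ketone. C8 becomes trigonal, so its configuration does not matter, and bicarbonate is too mild to move the alkene into the ring.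

Step 17
Reactants: 29 methyl 15-(tert-butyldiphenylsilyloxy)-7-oxolabda-8(17),13E-dien-19-oate
Product: 30 methyl 15-(tert-butyldiphenylsilyloxy)-7-hydroxylabda-8(17),13E-dien-19-oate (cis-fused; C7 epimers)
Conditions: NaBH4, CeCl3·7H2O, MeOH, −78 to 0 °C
Reagents that add atoms: none
Why: Luche reduction gives clean 1,2-reduction of the enone. The C7 configuration is irrelevant, because both epimers enter the same allyl intermediate in step 19.

Step 18
Reactants: 30 methyl 15-(tert-butyldiphenylsilyloxy)-7-hydroxylabda-8(17),13E-dien-19-oate
Product: 31 methyl 15-(tert-butyldiphenylsilyloxy)-7-(methoxycarbonyloxy)labda-8(17),13E-dien-19-oate (cis-fused; C7 epimers)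
Conditions: ClCO2Me, pyridine, DMAP (cat.), CH2Cl2, 0 °C
Reagents that add atoms: methyl chloroformate, COC(=O)Cl
Why: Carbonate formation on the secondary allylic alcohol provides the leaving group for ionisation by zerovalent palladium.

Step 19
Reactants: 31 methyl 15-(tert-butyldiphenylsilyloxy)-7-(methoxycarbonyloxy)labda-8(17),13E-dien-19-oate
Product: 32 methyl (4S,5S,9S,10R)-15-(tert-butyldiphenylsilyloxy)labda-8(17),13E-dien-19-oate (cis-fused)
Conditions: Pd(OAc)2 (5 mol %), PBu3 (10 mol %), HCO2NH4, 1,4-dioxane, 80 °C
Reagents that add atoms: none
Why: Tsuji formate reduction; ionisation gives the allylpalladium species spanning C7–C8–C17, and with PBu3 the formate-derived hydride is delivered to the more substituted terminus C7, which leaves the alkene exocyclic. The allylic silyl ether at C15 cannot ionise and stays.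

Step 20
Reactants: 32 methyl (4S,5S,9S,10R)-15-(tert-butyldiphenylsilyloxy)labda-8(17),13E-dien-19-oate
Product: 33 methyl (4S,5S,9S,10R)-15-hydroxylabda-8(17),13E-dien-19-oate (cis-fused)
Conditions: TBAF, THF, 0 °C to rt
Reagents that add atoms: none
Why: Fluoride desilylation; the hindered methyl ester and both alkenes are inert.

Step 21
Reactants: 33 methyl (4S,5S,9S,10R)-15-hydroxylabda-8(17),13E-dien-19-oate
Product: 34 methyl (4S,5S,9S,10R,13R,14R)-13,14-epoxy-15-hydroxylabd-8(17)-en-19-oate (cis-fused; CNP0175926.1)
Conditions: Ti(OiPr)4 (10 mol %), D-(−)-diethyl tartrate (12 mol %), t-BuOOH, 4 Å MS, CH2Cl2, −20 °C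
Reagents that add atoms: tert-butyl hydroperoxide, CC(C)(C)OO
Why: Sharpless asymmetric epoxidation; E allylic alcohols of the geraniol type give the (R,R)-epoxy alcohol with the D-(−)-tartrate, which sets C13 and C14 under reagent control. The exocyclic methylene has no directing hydroxyl and is not touched.

## Compound list

1 | propanal | CCC=O | starting material
2 | methyl acrylate | C=CC(=O)OC | starting material
3 | (E)-1-(prop-1-en-1-yl)pyrrolidine | C/C=C/N1CCCC1 | intermediate
4 | methyl 4-methyl-5-(pyrrolidin-1-yl)pent-4-enoate | COC(=O)CCC(C)=CN1CCCC1 | intermediate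
5 | methyl 4-methyl-5-oxopentanoate (racemic) | COC(=O)CCC(C)C=O | intermediate
6 | methyl vinyl ketone (but-3-en-2-one) | CC(=O)C=C | starting material
7 | methyl 4-formyl-4-methyl-7-oxooctanoate (racemic) | COC(=O)CCC(C)(C=O)CCC(C)=O | intermediate
8 | methyl 3-(1-methyl-4-oxocyclohex-2-en-1-yl)propanoate (racemic) | COC(=O)CCC1(C)C=CC(=O)CC1 | intermediate
9 | methyl 3-(1-methyl-4-oxocyclohexa-2,5-dien-1-yl)propanoate (achiral) | COC(=O)CCC1(C)C=CC(=O)C=C1 | intermediate
10 | 3-(1-methyl-4-oxocyclohexa-2,5-dien-1-yl)propanoic acid | OC(=O)CCC1(C)C=CC(=O)C=C1 | intermediate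
11 | 1-[3-(1-methyl-4-oxocyclohexa-2,5-dien-1-yl)propanoyl]-1H-imidazole | O=C(CCC1(C)C=CC(=O)C=C1)n1ccnc1 | intermediate
12 | methyl 2-methyl-5-(1-methyl-4-oxocyclohexa-2,5-dien-1-yl)-3-oxopentanoate (both C2 epimers, interconverting) | COC(=O)C(C)C(=O)CCC1(C)C=CC(=O)C=C1 | intermediate
13 | methyl (1R,4aR,8aS)-1,4a-dimethyl-2,7-dioxo-1,2,3,4,4a,7,8,8a-octahydronaphthalene-1-carboxylate (cis-fused; labdane C3 and C7 ketones, C8=C9) | O=C1C=C[C@@]2(C)CCC(=O)[C@](C)(C(=O)OC)[C@H]2C1 | intermediate
14 | methyl 2-hydroxy-1,4a-dimethyl-7-oxo-1,2,3,4,4a,7,8,8a-octahydronaphthalene-1-carboxylate, ring centres as in 13, carbinol (labdane C3) epimers | O=C1C=C[C@@]2(C)CCC(O)[C@](C)(C(=O)OC)[C@H]2C1 | intermediate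
15 | methyl 1,4a-dimethyl-7-oxo-2-(phenoxycarbonothioyloxy)-1,2,3,4,4a,7,8,8a-octahydronaphthalene-1-carboxylate, ring centres as in 13, C2 epimers | O=C1C=C[C@@]2(C)CCC(OC(=S)Oc3ccccc3)[C@](C)(C(=O)OC)[C@H]2C1 | intermediate
16 | methyl (1S,4aR,8aS)-1,4a-dimethyl-7-oxo-1,2,3,4,4a,7,8,8a-octahydronaphthalene-1-carboxylate (cis-fused) | O=C1C=C[C@@]2(C)CCC[C@](C)(C(=O)OC)[C@H]2C1 | intermediate
17 | but-3-yn-1-ol | C#CCCO | starting material
18 | tert-butyl(but-3-yn-1-yloxy)dimethylsilane | C#CCCO[Si](C)(C)C(C)(C)C | intermediate
19 | (E)-[4-(tert-butyldimethylsilyloxy)-2-methylbut-1-en-1-yl]dimethylalane | C[Al](C)/C=C(\C)CCO[Si](C)(C)C(C)(C)C | intermediate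
20 | lithium butyl[(E)-4-(tert-butyldimethylsilyloxy)-2-methylbut-1-en-1-yl]dimethylaluminate | [Li+].CCCC[Al-](C)(C)/C=C(\C)CCO[Si](C)(C)C(C)(C)C | intermediate
21 | (E)-5-(tert-butyldimethylsilyloxy)-3-methylpent-2-en-1-ol | OC/C=C(\C)CCO[Si](C)(C)C(C)(C)C | intermediate
22 | (E)-1-(tert-butyldiphenylsilyloxy)-5-(tert-butyldimethylsilyloxy)-3-methylpent-2-ene | CC(C)(C)[Si](C)(C)OCC/C(C)=C/CO[Si](c1ccccc1)(c1ccccc1)C(C)(C)C | intermediate
23 | (E)-5-(tert-butyldiphenylsilyloxy)-3-methylpent-3-en-1-ol | OCC/C(C)=C/CO[Si](c1ccccc1)(c1ccccc1)C(C)(C)C | intermediate
24 | (E)-(5-bromo-3-methylpent-2-en-1-yloxy)(tert-butyl)diphenylsilane | BrCC/C(C)=C/CO[Si](c1ccccc1)(c1ccccc1)C(C)(C)C | intermediate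
25 | (E)-[5-(tert-butyldiphenylsilyloxy)-3-methylpent-3-en-1-yl]magnesium bromide | Br[Mg]CC/C(C)=C/CO[Si](c1ccccc1)(c1ccccc1)C(C)(C)C | intermediate
26 | methyl 15-(tert-butyldiphenylsilyloxy)-7-(trimethylsilyloxy)-17-norlabda-7,13E-dien-19-oate, cis-fused, C11 cis to C20 methyl | C1=C(O[Si](C)(C)C)C[C@H]2[C@](C)(CCC[C@]2(C)C(=O)OC)[C@H]1CC/C(C)=C/CO[Si](c1ccccc1)(c1ccccc1)C(C)(C)C | intermediate
27 | methyl 15-(tert-butyldiphenylsilyloxy)-17-(dimethylamino)-7-oxolabd-13E-en-19-oate, cis-fused, C8 epimers | CN(C)CC1C(=O)C[C@H]2[C@](C)(CCC[C@]2(C)C(=O)OC)[C@H]1CC/C(C)=C/CO[Si](c1ccccc1)(c1ccccc1)C(C)(C)C | intermediate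
28 | N-methyl iodide (trimethylammonium salt) of 27 | C[N+](C)(C)CC1C(=O)C[C@H]2[C@](C)(CCC[C@]2(C)C(=O)OC)[C@H]1CC/C(C)=C/CO[Si](c1ccccc1)(c1ccccc1)C(C)(C)C.[I-] | intermediate
29 | methyl 15-(tert-butyldiphenylsilyloxy)-7-oxolabda-8(17),13E-dien-19-oate, cis-fused | C=C1C(=O)C[C@H]2[C@](C)(CCC[C@]2(C)C(=O)OC)[C@H]1CC/C(C)=C/CO[Si](c1ccccc1)(c1ccccc1)C(C)(C)C | intermediate
30 | methyl 15-(tert-butyldiphenylsilyloxy)-7-hydroxylabda-8(17),13E-dien-19-oate, cis-fused, C7 epimers | C=C1C(O)C[C@H]2[C@](C)(CCC[C@]2(C)C(=O)OC)[C@H]1CC/C(C)=C/CO[Si](c1ccccc1)(c1ccccc1)C(C)(C)C | intermediate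
31 | methyl 15-(tert-butyldiphenylsilyloxy)-7-(methoxycarbonyloxy)labda-8(17),13E-dien-19-oate, cis-fused, C7 epimers | C=C1C(OC(=O)OC)C[C@H]2[C@](C)(CCC[C@]2(C)C(=O)OC)[C@H]1CC/C(C)=C/CO[Si](c1ccccc1)(c1ccccc1)C(C)(C)C | intermediate
32 | methyl (4S,5S,9S,10R)-15-(tert-butyldiphenylsilyloxy)labda-8(17),13E-dien-19-oate, cis-fused | C=C1CC[C@H]2[C@](C)(CCC[C@]2(C)C(=O)OC)[C@H]1CC/C(C)=C/CO[Si](c1ccccc1)(c1ccccc1)C(C)(C)C | intermediate
33 | methyl (4S,5S,9S,10R)-15-hydroxylabda-8(17),13E-dien-19-oate, cis-fused | C=C1CC[C@H]2[C@](C)(CCC[C@]2(C)C(=O)OC)[C@H]1CC/C(C)=C/CO | intermediate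
34 | methyl (4S,5S,9S,10R,13R,14R)-13,14-epoxy-15-hydroxylabd-8(17)-en-19-oate, cis-fused (CNP0175926.1) | C=C1CC[C@H]2[C@](C)(CCC[C@]2(C)C(=O)OC)[C@H]1CC[C@@]1(C)O[C@@H]1CO | target

## Step count and least certain steps

Total: 21 steps (16 in the main line, 5 for the side-chain bromide 24). Longest linear sequence: 16 steps (steps 1–9 and 15–21, from propanal 1 to 34).

**Step 6 (key step).** The likeliest failure is poor enolate-face selectivity at C4, because the two chair-like transition states differ only in a methyl/methyl against a methyl/CH contact and the catalyst may not reinforce that bias. Incomplete discrimination of the two enone arms and a racemic background cyclisation caused by base traces are further possibilities.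

**Step 15.** The likeliest failure is attack on the concave face, or a mixture of C9 epimers, because the face that must be attacked also carries the angular methyl; sluggish addition at the neopentyl carbon is the second concern.

**Step 19.** The likeliest failure is hydride delivery to the CH2 terminus or beta-hydride elimination from the allylpalladium intermediate, which would give the endocyclic 7-ene or a diene, because the ring terminus C7 is the more hindered end. Fallback: the route sets out from 30 and returns at 32, and replaces the metal hydride by a sigmatropic hydrogen shift whose regiochemistry is fixed. Rhenium-catalysed 1,3-transposition of 30 (Ph3SiOReO3, Et2O, 0 °C) gives the thermodynamically favoured primary allylic alcohol methyl 15-(tert-butyldiphenylsilyloxy)-17-hydroxylabda-7,13E-dien-19-oate F1. A Mitsunobu reaction with 2-nitrobenzenesulfonylhydrazide (PPh3, diethyl azodicarboxylate, −30 °C) gives the N-allyl sulfonylhydrazine F2, which loses sulfinic acid on warming to the allylic diazene F3. Its retro-ene loss of nitrogen places hydrogen on C7 and the alkene at C8=C17, giving 32.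

**Step 9.** The likeliest failure is cyclisation of the C3 radical onto the enone: the sequence C3–C2–C1–C10–C9=C8 is a hex-5-enyl radical, and 5-exo closure onto C9 across ring A would be polarity-matched. Stannyl-radical reduction of the enone is a lesser risk. Fallback: the route sets out from 15 and returns at 16, with the radical acceptor removed for the duration of the radical step. Luche reduction of 15 gives the allylic alcohol thionocarbonate F4, Barton–McCombie reduction under the conditions of step 9 gives the deoxygenated allylic alcohol methyl 7-hydroxy-1,4a-dimethyl-1,2,3,4,4a,7,8,8a-octahydronaphthalene-1-carboxylate F5, and MnO2 reoxidises the allylic alcohol to enone 16.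

**Step 3.** The likeliest failure is incomplete or unselective dehydrogenation, and acid-promoted dienone–phenol rearrangement caused by the hydroquinone that accumulates at reflux. Fallback: the route sets out from 8 and returns at 9 by a two-stage dehydrogenation. Kinetic deprotonation at the alpha-prime carbon (LDA, THF, −78 °C; the ketone is more acidic than the ester) and silylation give methyl 3-[1-methyl-4-(trimethylsilyloxy)cyclohexa-2,4-dien-1-yl]propanoate F6, and Saegusa–Ito oxidation (Pd(OAc)2, MeCN, rt) gives dienone 9.

## Further compounds

F1 | step 19 | methyl 15-(tert-butyldiphenylsilyloxy)-17-hydroxylabda-7,13E-dien-19-oate, cis-fused | OCC1=CC[C@H]2[C@](C)(CCC[C@]2(C)C(=O)OC)[C@H]1CC/C(C)=C/CO[Si](c1ccccc1)(c1ccccc1)C(C)(C)C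
F2 | step 19 | N-(C17-allyl)-N-(2-nitrobenzenesulfonyl)hydrazine derived from F1 | NN(CC1=CC[C@H]2[C@](C)(CCC[C@]2(C)C(=O)OC)[C@H]1CC/C(C)=C/CO[Si](c1ccccc1)(c1ccccc1)C(C)(C)C)S(=O)(=O)c1ccccc1[N+](=O)[O-]
F3 | step 19 | C17 allylic diazene derived from F2 | N=NCC1=CC[C@H]2[C@](C)(CCC[C@]2(C)C(=O)OC)[C@H]1CC/C(C)=C/CO[Si](c1ccccc1)(c1ccccc1)C(C)(C)C
F4 | step 9 | methyl 7-hydroxy-1,4a-dimethyl-2-(phenoxycarbonothioyloxy)-1,2,3,4,4a,7,8,8a-octahydronaphthalene-1-carboxylate, ring centres as in 13, carbinol epimers | OC1C=C[C@@]2(C)CCC(OC(=S)Oc3ccccc3)[C@](C)(C(=O)OC)[C@H]2C1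
F5 | step 9 | methyl 7-hydroxy-1,4a-dimethyl-1,2,3,4,4a,7,8,8a-octahydronaphthalene-1-carboxylate, ring centres as in 16, C7 epimers | OC1C=C[C@@]2(C)CCC[C@](C)(C(=O)OC)[C@H]2C1
F6 | step 3 | methyl 3-[1-methyl-4-(trimethylsilyloxy)cyclohexa-2,4-dien-1-yl]propanoate | COC(=O)CCC1(C)C=CC(O[Si](C)(C)C)=CC1
A1 | alternative 1 | 2-methoxy-3-methylphenol | COc1c(C)cccc1O
A2 | alternative 1 | 6,6-dimethoxy-5-methylcyclohexa-2,4-dien-1-one | COC1(OC)C(C)=CC=CC1=O
A3 | alternative 1 | maleic anhydride | O=C1OC(=O)C=C1
A4 | alternative 1 | endo 8,8-dimethoxy-1-methyl-7-oxobicyclo[2.2.2]oct-5-ene-2,3-dicarboxylic anhydride | C[C@@]12C=C[C@@H](C(=O)C1(OC)OC)[C@@H]3C(=O)OC(=O)[C@H]23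
A5 | alternative 2 | methyl 1-methyl-6-oxo-1,2,3,4,6,7,8,8a-octahydronaphthalene-1-carboxylate (ring-fusion enone, C4 and C5 as in the target) | O=C1CC[C@H]2C(CCC[C@]2(C)C(=O)OC)=C1
A6 | alternative 2 | cis-fused 9-allyl-8-ketone with C20 methyl | O=C1CC[C@H]2[C@](C)(CCC[C@]2(C)C(=O)OC)[C@H]1CC=C
A7 | alternative 3 | triene with E 2-methyl enoate, C8 dioxolane, C9 side chain and Z diene | COC(=O)/C(C)=C/CCC1(OCCO1)[C@H](CC/C(C)=C/CO[Si](C)(C)C(C)(C)C)/C(C)=C\C=C
A8 | alternative 3 | cis-fused octalin with C1=C2, C8 dioxolane and TBS-protected side chain | O1CCOC12CC[C@H]3[C@](C)(C=CC[C@]3(C)C(=O)OC)[C@H]2CC/C(C)=C/CO[Si](C)(C)C(C)(C)C
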